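Substrate that meets free catalyst becomes target, and the free catalyst comes out unchanged; the reckoning starts from that easy step.

    substrate + free catalyst → free catalyst + target (k1 = 1400 M⁻¹ h⁻¹)
    substrate ⇌ dormant form (K2 = 0.73, k2 = 5.3 h⁻¹)
    2 free catalyst → spent catalyst (k3 = 4000 M⁻¹ h⁻¹)

substrate 0.20 M; free catalyst 2.0 mM

- for a step with 2 of a species take k times the square, and two of it per event
- what has gone from substrate into another species counts as reacted, even if it can come back
- a form made of two catalysts counts as two
- charge of substrate (flask): 0.20 M

- the form that holds most of the catalyst when 20% of the substrate are converted (spent catalyst / free catalyst)
- its share of the catalyst then
- factor on the rate of making target when 20% of the substrate are converted if free catalyst is charged twice over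
- factor on the rate when 20% of the substrate are converted if free catalyst is charged at 0.20 mM instead

My reckoning works with fractions left. The main step by itself, with free catalyst held at its charge, is pseudo-first-order: substrate falls at 2.80 h⁻¹, and reaching a fraction left of 80.0% takes 4.78 min. Adding the forward leak to dormant form raises the rate to 8.10 h⁻¹. The leak is faster than the main step, so the time shrinks to 1.65 min. The return from dormant form stays out of my reckoning.

Then comes the loss of free catalyst. Its reciprocal climbs in a straight line, so its fraction left is one over one plus the time multiplied by the catalyst clock. The catalyst clock, 16.0 h⁻¹, is twice the constant of the loss step times the charge. After 1.65 min, free catalyst keeps 69.4%, so it holds more than spent catalyst. At that conversion the compared flasks hold equal substrate, so a rate factor is a ratio of free catalyst. The same steps leave 60.4% in the flask with the doubled charge, a factor of 1.74. They leave 94.0% in the flask charged at 0.20 mM, a factor of 0.135.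

The forecast also names free catalyst, but with 66% and factors of 1.68 and 0.141, which differ from mine. Of the way to that conversion it says: “leakage to dormant form dominates, with catalysis adding to it”.

The flask reaches that conversion after 1.93 min, later than my time. There, free catalyst holds 66.0% and spent catalyst 34.0%. The factors are 1.68 and 0.141, as the forecast gave them.

At 1.93 min the clock gives a fraction left of 66.0%. Part of what holds the rate down at that moment is the loss of free catalyst in pairs: the run without that step makes target 1.51 times as fast, and one plus clock times time gives 1.51. The apparent order in free catalyst there is 0.77; it stands at 1.0 in the run without that loss and at 1.0 in the run without the step to dormant form, so the two together hold it below that value. The flask charged at 0.20 mM has a clock of 1.60 h⁻¹ and is reckoned to keep 94.0%. Its charge ratio, times 94.0% over 66.0%, gives 0.142, and the run gives 0.141.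

(The constants come from no measurement; the result is computed.)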